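**Retrosynthetic overview**

- Feature: in each benzopyranone the ring oxygen (O1, O1′) sits on C8a (C8a′), ortho to the C4a–C4=C3–C2(=O) chain, on a benzene ring with OMe at C6 and C8 and oxygen at C7. Each half is therefore a sinapic acid oxygenated at one ring C–H, and the C3–O–C7′ ether is the 8-O-4′ link of a sinapic acid dehydrodimer.
- Last operation: removal of a benzyl group from the C7 oxygen.
- Key disconnection: C8a–O1 and C8a′–O1′ are cut together, leading back to the 7-O-benzyl 8-O-4′ disinapic diacid. Both pyranone rings form in one photocatalytic oxidative lactonization.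
- The diacid comes from a Perkin condensation (Cα=Cβ of the aryloxyacrylic acid) between O-benzylsyringaldehyde and the aryloxyacetic acid made from methyl sinapate and tert-butyl bromoacetate, followed by ester hydrolysis.
- Ring order: both benzene rings are bought; the two pyranone rings are formed together in the key step.

Key step: step 7

Remark: the target has no stereogenic element, so only alkene geometry in the intermediates needs specifying; the order of the two isomerizations and closures in step 7 is not fixed, and the intermediates drawn there show one representative order.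

**Route**

Step 1
Reactants: 1 sinapic acid
Product: 2 methyl sinapate, methyl (E)-3-(4-hydroxy-3,5-dimethoxyphenyl)prop-2-enoate
Conditions: MeOH, H2SO4 (cat.), reflux
Reagents that add atoms: methanol, CO
Why: Fischer esterification should convert the acid cleanly, since the phenol and the alkene are inert to acidic methanol.

Step 2
Reactants: 2 methyl sinapate; 3 tert-butyl bromoacetate
Product: 4 methyl (E)-3-[4-(2-tert-butoxy-2-oxoethoxy)-3,5-dimethoxyphenyl]prop-2-enoate
Conditions: K2CO3, DMF, 60 °C
Reagents that add atoms: none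
Why: Williamson etherification of the acidic 2,6-dimethoxyphenoxide with a reactive α-bromo ester (SN2) should proceed without touching the methyl cinnamate.

Step 3
Reactants: 4 methyl (E)-3-[4-(2-tert-butoxy-2-oxoethoxy)-3,5-dimethoxyphenyl]prop-2-enoate
Product: 5 2-{2,6-dimethoxy-4-[(E)-3-methoxy-3-oxoprop-1-en-1-yl]phenoxy}acetic acid
Conditions: TFA/CH2Cl2 1:2, 0 °C to rt
Reagents that add atoms: none
Why: Acidolysis of the tert-butyl ester by alkyl–oxygen cleavage should free only the acetic acid arm and leave the methyl ester and the alkene intact.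

Step 4
Reactants: 6 syringaldehyde; 7 benzyl bromide
Product: 8 4-(benzyloxy)-3,5-dimethoxybenzaldehyde
Conditions: K2CO3, DMF, 60 °C
Reagents that add atoms: none
Why: Williamson benzylation of the phenoxide should give the benzyl ether, which is stable to the anhydride, base and photo-oxidation steps that follow.

Step 5
Reactants: 5 2-{2,6-dimethoxy-4-[(E)-3-methoxy-3-oxoprop-1-en-1-yl]phenoxy}acetic acid; 8 4-(benzyloxy)-3,5-dimethoxybenzaldehyde
Product: 10 (Z)-3-[4-(benzyloxy)-3,5-dimethoxyphenyl]-2-{2,6-dimethoxy-4-[(E)-3-methoxy-3-oxoprop-1-en-1-yl]phenoxy}prop-2-enoic acid, via acetic mixed anhydride 9 (not isolated)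
Conditions: Ac2O (4 equiv), Et3N (3 equiv), 110 °C; then H2O, 60 °C; aq HCl
Reagents that add atoms: none
Why: In this Perkin condensation the mixed anhydride 9 is enolized by Et3N, adds to the aldehyde and loses acetate, which should favour the isomer with carboxyl trans to the β-aryl group (Z by CIP) while the methyl cinnamate and benzyl ether stay inert.

Step 6
Reactants: 10 (Z)-3-[4-(benzyloxy)-3,5-dimethoxyphenyl]-2-{2,6-dimethoxy-4-[(E)-3-methoxy-3-oxoprop-1-en-1-yl]phenoxy}prop-2-enoic acid
Product: 11 (Z)-3-[4-(benzyloxy)-3,5-dimethoxyphenyl]-2-{4-[(E)-2-carboxyethenyl]-2,6-dimethoxyphenoxy}prop-2-enoic acid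
Conditions: LiOH·H2O (5 equiv), THF/MeOH/H2O, rt; then 1 M HCl
Reagents that add atoms: lithium hydroxide (hydroxide oxygen), [Li+].[OH-]
Why: Saponification of the methyl cinnamate should give the diacid, since the aryl ethers, the enol ether (present as its carboxylate) and the benzyl ether resist aqueous hydroxide at room temperature.

Step 7
Reactants: 11 (Z)-3-[4-(benzyloxy)-3,5-dimethoxyphenyl]-2-{4-[(E)-2-carboxyethenyl]-2,6-dimethoxyphenoxy}prop-2-enoic acid
Product: 14 7-(benzyloxy)-3-[(6,8-dimethoxy-2-oxo-2H-chromen-7-yl)oxy]-6,8-dimethoxy-2H-chromen-2-one, via doubly isomerized diacid 12 (not isolated), via monolactone acid 13 (not isolated)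
Conditions: (−)-riboflavin (20 mol %), O2 (1 atm), MeCN/MeOH 1:1 (5 mM), 402 nm LEDs, rt
Reagents that add atoms: none
Why: Proposed new method: the excited flavin should first act as triplet sensitizer, scrambling both alkene geometries so that isomers with carboxyl cis to the arene (as in 12) are continuously supplied, and then as one-electron oxidant, turning each 4-alkoxy-3,5-dimethoxyaryl-ethene unit into an arene radical cation to whose ortho carbon (ortho to one methoxy, para to the other, where spin and charge reside) the neighbouring carboxylate adds; a second oxidation with loss of the ring proton rearomatizes, and O2 reoxidizes the reduced flavin to give H2O2. The closest known reaction type is the riboflavin-photocatalysed one-pot E-to-Z isomerization/oxidative cyclization of single cinnamic acids to coumarins; a twofold closure in one molecule, one of them on an α-aryloxyacrylic acid, is not established. Each pyranone ring closes in a six-membered mode by carboxyl-oxygen-to-aryl-carbon bond formation (C8a–O1 for the 3-aryloxy ring, C8a′–O1′ for the other). No stereocentre is created. The step needs chemoselectivity (arene oxidation and carboxylate capture ahead of phenoxyl chemistry, benzylic oxidation or alkene oxygenation) and the correct alkene geometry, but no regiocontrol: the phenol is masked as a benzyl ether, each ring is symmetric about its C1–C4 axis so both ortho carbons are equivalent, and irreversible lactonization drains the photostationary mixture.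

Step 8
Reactants: 14 7-(benzyloxy)-3-[(6,8-dimethoxy-2-oxo-2H-chromen-7-yl)oxy]-6,8-dimethoxy-2H-chromen-2-one
Product: 15 7-hydroxy-3-[(6,8-dimethoxy-2-oxo-2H-chromen-7-yl)oxy]-6,8-dimethoxy-2H-chromen-2-one
Conditions: H2 (1 atm), 10% Pd/C, EtOAc/THF, rt, stopped when 14 is consumed
Reagents that add atoms: none
Why: Hydrogenolysis of the benzylic C–O bond should be faster than reduction of the pyranone double bonds and leaves the methyl ethers, the diaryl-type ether and both lactones untouched.

**Compound list**

1 | sinapic acid | COc1cc(/C=C/C(O)=O)cc(OC)c1O | starting material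
2 | methyl sinapate | COC(=O)/C=C/c1cc(OC)c(O)c(OC)c1 | intermediate
3 | tert-butyl bromoacetate | CC(C)(C)OC(=O)CBr | starting material
4 | methyl (E)-3-[4-(2-tert-butoxy-2-oxoethoxy)-3,5-dimethoxyphenyl]prop-2-enoate | COC(=O)/C=C/c1cc(OC)c(OCC(=O)OC(C)(C)C)c(OC)c1 | intermediate
5 | 2-{2,6-dimethoxy-4-[(E)-3-methoxy-3-oxoprop-1-en-1-yl]phenoxy}acetic acid | COC(=O)/C=C/c1cc(OC)c(OCC(O)=O)c(OC)c1 | intermediate
6 | syringaldehyde | COc1cc(C=O)cc(OC)c1O | starting material
7 | benzyl bromide | BrCc1ccccc1 | starting material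
8 | 4-(benzyloxy)-3,5-dimethoxybenzaldehyde | COc1cc(C=O)cc(OC)c1OCc1ccccc1 | intermediate
9 | acetic 2-{2,6-dimethoxy-4-[(E)-3-methoxy-3-oxoprop-1-en-1-yl]phenoxy}acetic anhydride | COC(=O)/C=C/c1cc(OC)c(OCC(=O)OC(C)=O)c(OC)c1 | intermediate (not isolated)
10 | (Z)-3-[4-(benzyloxy)-3,5-dimethoxyphenyl]-2-{2,6-dimethoxy-4-[(E)-3-methoxy-3-oxoprop-1-en-1-yl]phenoxy}prop-2-enoic acid | COC(=O)/C=C/c1cc(OC)c(O/C(C(O)=O)=C\c2cc(OC)c(OCc3ccccc3)c(OC)c2)c(OC)c1 | intermediate
11 | (Z)-3-[4-(benzyloxy)-3,5-dimethoxyphenyl]-2-{4-[(E)-2-carboxyethenyl]-2,6-dimethoxyphenoxy}prop-2-enoic acid | OC(=O)/C=C/c1cc(OC)c(O/C(C(O)=O)=C\c2cc(OC)c(OCc3ccccc3)c(OC)c2)c(OC)c1 | intermediate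
12 | (E)-3-[4-(benzyloxy)-3,5-dimethoxyphenyl]-2-{4-[(Z)-2-carboxyethenyl]-2,6-dimethoxyphenoxy}prop-2-enoic acid | OC(=O)/C=C\c1cc(OC)c(O/C(C(O)=O)=C/c2cc(OC)c(OCc3ccccc3)c(OC)c2)c(OC)c1 | intermediate (not isolated)
13 | (Z)-3-{4-[(7-benzyloxy-6,8-dimethoxy-2-oxo-2H-chromen-3-yl)oxy]-3,5-dimethoxyphenyl}prop-2-enoic acid | OC(=O)/C=C\c1cc(OC)c(Oc2cc3cc(OC)c(OCc4ccccc4)c(OC)c3oc2=O)c(OC)c1 | intermediate (not isolated)
14 | 7-(benzyloxy)-3-[(6,8-dimethoxy-2-oxo-2H-chromen-7-yl)oxy]-6,8-dimethoxy-2H-chromen-2-one | COc1cc2cc(Oc3c(OC)cc4ccc(=O)oc4c3OC)c(=O)oc2c(OC)c1OCc1ccccc1 | intermediate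
15 | 7-hydroxy-3-[(6,8-dimethoxy-2-oxo-2H-chromen-7-yl)oxy]-6,8-dimethoxy-2H-chromen-2-one | COc1cc2cc(Oc3c(OC)cc4ccc(=O)oc4c3OC)c(=O)oc2c(OC)c1O | target

**Step count**

Total: 8 steps. Longest linear sequence: 7 steps (1, 2, 3, 5, 6, 7, 8, from sinapic acid).

**Steps most likely to fail**

1. Step 7 (Proposed new method). What may go wrong: oxidative loss of the benzyl group at its benzylic C–H, photo-oxygenation and cleavage of the electron-rich enol-ether alkene, or stalling after the first lactonization so that the second ring never closes.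
Fallback (known chemistry; the 3-aryloxy pyranone is closed by a Perkin-type coumarin condensation and the other coumarin is bought closed). It sets out from aldehyde 8 and bromoacetate 3 and returns to the route at 14. Aldehyde 8 would be brominated at its only free ring position (NBS, MeCN) to 4-(benzyloxy)-2-bromo-3,5-dimethoxybenzaldehyde F1. This would be protected (ethylene glycol, TsOH, toluene, Dean–Stark) as 2-[4-(benzyloxy)-2-bromo-3,5-dimethoxyphenyl]-1,3-dioxolane F2. Bromine–lithium exchange (n-BuLi, THF, −78 °C), borylation (B(OMe)3) and oxidation (H2O2, NaOH) would give 3-(benzyloxy)-6-(1,3-dioxolan-2-yl)-2,4-dimethoxyphenol F3, and hydrolysis (aq HCl, THF) would give 4-(benzyloxy)-2-hydroxy-3,5-dimethoxybenzaldehyde F4. Separately, purchased isofraxidin (7-hydroxy-6,8-dimethoxycoumarin) F5 would be O-alkylated with 3 (K2CO3, DMF) to tert-butyl 2-[(6,8-dimethoxy-2-oxo-2H-chromen-7-yl)oxy]acetate F6 and cleaved with TFA to 2-[(6,8-dimethoxy-2-oxo-2H-chromen-7-yl)oxy]acetic acid F7. Condensation of F4 with F7 (Ac2O, Et3N, 110 °C), the classical route from salicylaldehydes and aryloxyacetic acids to 3-aryloxycoumarins, should give 14 directly.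

2. Step 5. What may go wrong: sluggish condensation with the electron-rich, weakly electrophilic aldehyde, decomposition of the mixed anhydride on prolonged heating, and difficult purification of the acid from the neutral and acidic side products.
Fallback (olefination instead of condensation). It sets out from methyl sinapate 2 and aldehyde 8 and returns at 11. Rh2(OAc)4-catalysed O–H insertion of ethyl diazo(diethoxyphosphoryl)acetate into the phenol of 2 (toluene, 80 °C) would give methyl (E)-3-{4-[1-(diethoxyphosphoryl)-2-ethoxy-2-oxoethoxy]-3,5-dimethoxyphenyl}prop-2-enoate F8. Horner–Wadsworth–Emmons olefination of 8 with F8 (LiCl, DBU, MeCN) should give ethyl 3-[4-(benzyloxy)-3,5-dimethoxyphenyl]-2-{2,6-dimethoxy-4-[(E)-3-methoxy-3-oxoprop-1-en-1-yl]phenoxy}prop-2-enoate F9. F9 is drawn as the Z isomer; a mixture of enol-ether geometries is acceptable because step 7 equilibrates them. Saponification of both esters (LiOH, THF/MeOH/H2O) returns the route at 11.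

3. Step 8. What may go wrong: over-reduction of the unsubstituted C3′=C4′ pyranone double bond to the dihydrocoumarin before debenzylation is complete.
Fallback (Lewis-acid dealkylation instead of reduction). It sets out from 14 and returns at 15: BCl3 with pentamethylbenzene as benzyl-cation scavenger in CH2Cl2 at −78 °C, quenched cold so that the methyl ethers are not attacked. No new compound is made on the way.

**Further compounds**

F1 | step 7 | 4-(benzyloxy)-2-bromo-3,5-dimethoxybenzaldehyde | COc1cc(C=O)c(Br)c(OC)c1OCc1ccccc1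
F2 | step 7 | 2-[4-(benzyloxy)-2-bromo-3,5-dimethoxyphenyl]-1,3-dioxolane | COc1cc(C2OCCO2)c(Br)c(OC)c1OCc1ccccc1
F3 | step 7 | 3-(benzyloxy)-6-(1,3-dioxolan-2-yl)-2,4-dimethoxyphenol | COc1cc(C2OCCO2)c(O)c(OC)c1OCc1ccccc1
F4 | step 7 | 4-(benzyloxy)-2-hydroxy-3,5-dimethoxybenzaldehyde | COc1cc(C=O)c(O)c(OC)c1OCc1ccccc1
F5 | step 7 | isofraxidin, 7-hydroxy-6,8-dimethoxy-2H-chromen-2-one (purchased building block) | COc1cc2ccc(=O)oc2c(OC)c1O
F6 | step 7 | tert-butyl 2-[(6,8-dimethoxy-2-oxo-2H-chromen-7-yl)oxy]acetate | COc1cc2ccc(=O)oc2c(OC)c1OCC(=O)OC(C)(C)C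
F7 | step 7 | 2-[(6,8-dimethoxy-2-oxo-2H-chromen-7-yl)oxy]acetic acid | COc1cc2ccc(=O)oc2c(OC)c1OCC(O)=O
F8 | step 5 | methyl (E)-3-{4-[1-(diethoxyphosphoryl)-2-ethoxy-2-oxoethoxy]-3,5-dimethoxyphenyl}prop-2-enoate | COC(=O)/C=C/c1cc(OC)c(OC(C(=O)OCC)P(=O)(OCC)OCC)c(OC)c1
F9 | step 5 | ethyl (Z)-3-[4-(benzyloxy)-3,5-dimethoxyphenyl]-2-{2,6-dimethoxy-4-[(E)-3-methoxy-3-oxoprop-1-en-1-yl]phenoxy}prop-2-enoate | COC(=O)/C=C/c1cc(OC)c(O/C(C(=O)OCC)=C\c2cc(OC)c(OCc3ccccc3)c(OC)c2)c(OC)c1
F0 | step 8 | none | none
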